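Everything rests on cutting the C3–C3' bond between the two pyrrole rings, after recognising that each N1–C2(Br)=C3 unit is a disguised lactam: a 2-bromoindole is the POBr3 product of an oxindole. C3 then becomes the acidic α-carbon of one oxindole, and the other half, raised to the isatin level, offers an electrophilic C3 ketone. One acid-catalysed aldol condensation of 5,6-dibromoisatin with 5,6-dibromooxindole forges C3=C3' as a tetrabromoisoindigo, which zinc reduces in the same flask to the 3,3'-bioxindole. Double deoxybromination then aromatises both rings.

Key step: step 3

Assumption: compound 6 is carried forward as its mixture of meso and racemic diastereomers, so its SMILES carries no stereodescriptors; the target has no stereocentre and its C3–C3' axis is taken as racemic.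

Step 1
Reactants: 1 6-bromoisatin (6-bromo-1H-indole-2,3-dione)
Product: 2 5,6-dibromoisatin (5,6-dibromo-1H-indole-2,3-dione)
Conditions: NBS (1.05 equiv), conc. H2SO4, 0 °C to rt
Reagents that add atoms: N-bromosuccinimide, O=C1CCC(=O)N1Br
Why: Electrophilic aromatic bromination with acid-activated NBS should go to C5, the position para to the ring nitrogen that isatins brominate first and that is also ortho to the C6 bromine, while one equivalent of reagent limits attack at C7.

Step 2
Reactants: 3 6-bromooxindole (6-bromoindolin-2-one)
Product: 4 5,6-dibromooxindole (5,6-dibromoindolin-2-one)
Conditions: NBS (1.0 equiv), MeCN, −10 to 0 °C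
Reagents that add atoms: N-bromosuccinimide, O=C1CCC(=O)N1Br
Why: Electrophilic aromatic bromination para to the anilide nitrogen (C5) is the established outcome for oxindoles with NBS in a cold polar aprotic solvent, where ionic ring bromination should outrun C3 bromination.

Step 3
Reactants: 2 5,6-dibromoisatin; 4 5,6-dibromooxindole
Product: 6 5,5',6,6'-tetrabromo-3,3'-biindoline-2,2'-dione, via (E)-5,5',6,6'-tetrabromoisoindigo 5 (not isolated)
Conditions: AcOH, conc. HCl (cat.), reflux; then Zn dust (5 equiv), 90 °C, same pot, N2
Reagents that add atoms: none
Why: The enol of oxindole 4 should add through C3 to the protonated C3 ketone of isatin 2, and the resulting tertiary carbinol should lose water to give the C3=C3' alkene of isoindigo 5; Zn in the acidic medium then transfers two electrons to this electron-poor alkene, and protonation at C3 and C3' gives 6. The closest known reaction type is the acid-catalysed isatin–oxindole aldol condensation to isoindigos, followed by Zn/AcOH reduction of an isoindigo to its dihydro compound. No ring is closed. The two new stereocentres at C3 and C3' are set without control by protonation, and both diastereomers are used because step 4 makes both carbons sp2 again. Cross-selectivity is built into the partners, since only 2 carries a ketone and cannot enolise and only 4 carries the acidic CH2, and the C3 ketone of 2 is far more electrophilic than either lactam carbonyl. Zn should reduce the low-lying LUMO of the cross-conjugated bis-lactam alkene in preference to the aryl C–Br bonds.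

Step 4
Reactants: 6 5,5',6,6'-tetrabromo-3,3'-biindoline-2,2'-dione
Product: 7 2,2',5,5',6,6'-hexabromo-1H,1'H-3,3'-biindole
Conditions: POBr3 (5 equiv), imidazole (2.5 equiv), ClCH2CH2Cl, 80 °C; then ice-water
Reagents that add atoms: phosphoryl tribromide, O=P(Br)(Br)Br
Why: This is the known oxindole-to-2-bromoindole deoxybromination run on both lactams: O-phosphorylation, bromide addition–elimination at C2 and a proton shift from C3 to N1 should aromatise each pyrrole ring and erase the C3 stereocentres, with imidazole buffering the HBr that would otherwise attack the 2-bromoindole.

Compound list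
1 | 6-bromoisatin | O=C1Nc2cc(Br)ccc2C1=O | starting material
2 | 5,6-dibromoisatin | O=C1Nc2cc(Br)c(Br)cc2C1=O | intermediate
3 | 6-bromooxindole | O=C1Cc2ccc(Br)cc2N1 | starting material
4 | 5,6-dibromooxindole | O=C1Cc2cc(Br)c(Br)cc2N1 | intermediate
5 | (E)-5,5',6,6'-tetrabromoisoindigo ((E)-5,5',6,6'-tetrabromo-[3,3'-biindolinylidene]-2,2'-dione) | O=C1Nc2cc(Br)c(Br)cc2/C1=C1\C(=O)Nc2cc(Br)c(Br)cc21 | intermediate (not isolated)
6 | 5,5',6,6'-tetrabromo-3,3'-biindoline-2,2'-dione (meso and racemic diastereomers) | O=C1Nc2cc(Br)c(Br)cc2C1C1C(=O)Nc2cc(Br)c(Br)cc21 | intermediate
7 | 2,2',5,5',6,6'-hexabromo-1H,1'H-3,3'-biindole | Brc1cc2[nH]c(Br)c(-c3c(Br)[nH]c4cc(Br)c(Br)cc34)c2cc1Br | target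

Total step count: 4
Longest linear sequence: 3 (step 1 or step 2, then steps 3 and 4)

Steps most likely to fail

Step 4. The bis-lactam 6 is a 1,4-dicarbonyl compound, so after the first activation the second lactam oxygen may close onto C2 and give an oxygen-bridged cyclodehydration product instead of taking up bromide. The second deoxybromination may also stall, or HBr may degrade the 2-bromoindole as it forms. The fallback sets out from 6 and separates deoxygenation from bromination. DIBAL-H in toluene/THF (0 °C to rt, acidic work-up) should reduce each lactam to the hemiaminal, which dehydrates to the indole and gives 5,5',6,6'-tetrabromo-1H,1'H-3,3'-biindole F1. NBS (2.0 equiv, THF, −78 to 0 °C) should then brominate the two free C2 positions of these 3-substituted indoles, and the sequence comes back to the route at 7.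

Step 3. The tetrabromoisoindigo 5 is expected to crystallise as a very insoluble pigment, so the heterogeneous zinc reduction may stall on the solid, or forcing it may begin to hydrogenolyse C–Br bonds. The fallback sets out from 2 and 4 and never lets the pigment form. Piperidine (cat.) in EtOH at rt should stop at the base-catalysed aldol addition and give the soluble 5,5',6,6'-tetrabromo-3-hydroxy-3,3'-biindoline-2,2'-dione F2. Treating F2 with Zn dust in AcOH/conc. HCl at 60 °C should ionise and dehydrate the tertiary carbinol in solution and reduce the alkene as it appears, and the sequence comes back to the route at 6.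

Step 2. Bromination of 3 may divide between C5 of the arene and the enolisable C3 methylene, or run on to polybromides. The fallback sets out from 2, whose bromine pattern is already fixed, and uses a Wolff–Kishner reduction of the C3 ketone. Hydrazine hydrate in refluxing EtOH should give (Z)-5,6-dibromo-3-hydrazonoindolin-2-one F3, and NaOEt in refluxing EtOH should then expel dinitrogen, so that the sequence comes back to the route at 4.

Further compounds
F1 | step 4 | 5,5',6,6'-tetrabromo-1H,1'H-3,3'-biindole | Brc1cc2[nH]cc(-c3c[nH]c4cc(Br)c(Br)cc34)c2cc1Br
F2 | step 3 | 5,5',6,6'-tetrabromo-3-hydroxy-3,3'-biindoline-2,2'-dione (diastereomer mixture) | O=C1Nc2cc(Br)c(Br)cc2C1(O)C1C(=O)Nc2cc(Br)c(Br)cc21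
F3 | step 2 | (Z)-5,6-dibromo-3-hydrazonoindolin-2-one | N/N=C1\C(=O)Nc2cc(Br)c(Br)cc21
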